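**Retrosynthetic overview**
- The route rests on the tetrasubstituted C7=C11 butenolide (O6–C12(=O)–C11=C7, with C13H2OAc on C11) fused to the ten-membered carbocycle C1–C10. It is read as a C7≡C11 alkyne plus the C6 aldehyde plus CO, joined on divalent titanium in one operation: the ten-membered ring closes at C6–C7, then the lactone at O6–C12.
- The open-chain ynal is cut at C1–C2 (Grignard reagent plus masked C1 aldehyde) and at C7–C8 (acyl Sonogashira coupling). C10 comes from (R)-citramalic acid, C8 from a Noyori ynone reduction, and C4/C5 from a Sharpless epoxidation of an (E)-allylic alcohol made by Negishi carboalumination.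
- C1 goes through the annulation as a silyl-protected alcohol. A free C1 ketone and the C7≡C11 alkyne are a δ,ε-alkynyl ketone (tether C10–C9–C8) that would close a five-membered ring instead of the ten-membered one.
- End game: C1 ketone, then desilylation, C13 acetate and C8 tiglate.

Key step: step 16

**Remarks on the chemistry (assumptions)**
- Germacrane numbering is used: ring C1–C10, C11 the butenolide α-carbon, C12 the lactone carbonyl, C13 the CH2O carbon, methyl groups on C4 and C10.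
- tert-Butyldimethyl(prop-2-yn-1-yloxy)silane and tert-butyl(but-3-yn-1-yloxy)dimethylsilane are taken as commercial (each is one silylation from propargyl alcohol or 3-butyn-1-ol).
- The C1 carbinol is drawn (1R), the epimer predicted by chelation control in step 10. C1 becomes the ketone in step 18, so its configuration does not reach the target.
- In the target (4R,5R,6S) the epoxide C5–O bond and the C6–O bond are syn in the zigzag sense. Simple Felkin–Anh addition to an α,β-epoxy aldehyde would give the anti isomer, so the required rotamer is discussed in step 16.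

**Route**

Step 1
Reactants: 1 (R)-citramalic acid
Product: 2 2-[(4R)-2,2,4-trimethyl-5-oxo-1,3-dioxolan-4-yl]acetic acid
Conditions: 2,2-dimethoxypropane, TsOH·H2O (cat.), acetone, rt
Reagents that add atoms: 2,2-dimethoxypropane, COC(C)(C)OC
Why: Acid-catalysed acetal exchange ties the α-hydroxy acid into the five-membered dioxolanone and leaves the β-carboxyl free, so that C1 and C8 are told apart while the C10 stereocentre is untouched.

Step 2
Reactants: 2; 3 tert-butyldimethyl(prop-2-yn-1-yloxy)silane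
Product: 5 (5R)-5-[5-(tert-butyldimethylsilyloxy)-2-oxopent-3-yn-1-yl]-2,2,5-trimethyl-1,3-dioxolan-4-one, via acid chloride 4 (not isolated)
Conditions: (COCl)2, DMF (cat.), CH2Cl2, 0 °C → rt, evaporate; then 3, PdCl2(PPh3)2 (2 mol%), CuI (4 mol%), Et3N (1.2 equiv), THF, rt
Reagents that add atoms: none
Why: Acid chloride formation followed by acyl Sonogashira coupling with the terminal alkyne forms C7–C8 under conditions that the dioxolanone and the silyl ether should tolerate.

Step 3
Reactants: 5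
Product: 6 (5R)-5-[(2S)-5-(tert-butyldimethylsilyloxy)-2-hydroxypent-3-yn-1-yl]-2,2,5-trimethyl-1,3-dioxolan-4-one
Conditions: Ru(p-cymene)[(S,S)-TsNCH(Ph)CH(Ph)NH] (2 mol%), i-PrOH, rt
Reagents that add atoms: none
Why: Noyori asymmetric transfer hydrogenation of an ynone, in which the alkynyl group plays the part of the aryl group, should set C8 as (S) under catalyst control, and the base-free medium avoids β-elimination of the C10 oxygen.

Step 4
Reactants: 6
Product: 7 (5R)-5-[(2S)-2,5-bis(tert-butyldimethylsilyloxy)pent-3-yn-1-yl]-2,2,5-trimethyl-1,3-dioxolan-4-one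
Conditions: TBSOTf, 2,6-lutidine, CH2Cl2, −78 °C
Reagents that add atoms: tert-butyldimethylsilyl triflate, CC(C)(C)[Si](C)(C)OS(=O)(=O)C(F)(F)F
Why: Silylation with the triflate at −78 °C should cap the C8 hydroxyl before it can translactonise onto the dioxolanone carbonyl.

Step 5
Reactants: 7
Product: 8 (5R)-5-[(2S)-2,5-bis(tert-butyldimethylsilyloxy)pent-3-yn-1-yl]-2,2,5-trimethyl-1,3-dioxolan-4-ol (anomer mixture)
Conditions: i-Bu2AlH (1.1 equiv), CH2Cl2, −78 °C; aq. potassium sodium tartrate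
Reagents that add atoms: none
Why: Partial reduction of the dioxolanone at −78 °C should stop at the cyclic hemiacetal, a masked C1 aldehyde with the C10 oxygen still protected.

Step 6
Reactants: 9 tert-butyl(but-3-yn-1-yloxy)dimethylsilane
Product: 12 (2E)-5-(tert-butyldimethylsilyloxy)-3-methylpent-2-en-1-ol, via alkenylalane 10 (not isolated), via lithium aluminate 11 (not isolated)
Conditions: AlMe3 (2.5 equiv), Cp2ZrCl2 (0.25 equiv), CH2Cl2, 0 °C → rt; then n-BuLi, hexane, 0 °C; (CH2O)n, THF, rt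
Reagents that add atoms: trimethylaluminium, C[Al](C)C; formaldehyde (from paraformaldehyde), C=O
Why: Zirconium-catalysed syn carboalumination (Negishi) puts methyl on the internal and aluminium on the terminal alkyne carbon, and the derived aluminate adds to formaldehyde with retention to give the (E)-trisubstituted allylic alcohol (C2–C6 unit).

Step 7
Reactants: 12
Product: 13 tert-butyl({(3E)-5-[(4-methoxybenzyl)oxy]-3-methylpent-3-en-1-yl}oxy)dimethylsilane
Conditions: NaH, 4-methoxybenzyl chloride, Bu4NI (cat.), DMF, 0 °C → rt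
Reagents that add atoms: 4-methoxybenzyl chloride, COc1ccc(CCl)cc1
Why: Williamson etherification protects the allylic C6 oxygen as a PMB ether, which survives the Grignard chemistry and is removable later beside silyl ethers and an acetate.

Step 8
Reactants: 13
Product: 14 (3E)-5-[(4-methoxybenzyl)oxy]-3-methylpent-3-en-1-ol
Conditions: Bu4NF, THF, 0 °C → rt
Reagents that add atoms: none
Why: Fluoride cleaves the primary silyl ether and leaves the PMB ether and the alkene geometry untouched.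

Step 9
Reactants: 14
Product: 15 1-({[(2E)-5-bromo-3-methylpent-2-en-1-yl]oxy}methyl)-4-methoxybenzene
Conditions: CBr4, PPh3, CH2Cl2, 0 °C
Reagents that add atoms: carbon tetrabromide, BrC(Br)(Br)Br
Why: Appel bromination converts the primary homoallylic alcohol into the bromide under neutral conditions.

Step 10
Reactants: 8; 15
Product: 18 (2E,6R,7R,9S)-9,12-bis(tert-butyldimethylsilyloxy)-1-[(4-methoxybenzyl)oxy]-3,7-dimethyldodec-2-en-10-yne-6,7-diol, via Grignard reagent 16 (not isolated), via aldehyde alkoxide 17 (not isolated)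
Conditions: 15, Mg turnings, THF, rt (gives 16, 3.0 equiv); 8 in THF added at −78 °C, then 0 °C; aq. NH4Cl
Reagents that add atoms: none
Why: Grignard addition to a lactol: the reagent opens 8 to the magnesium alkoxide of the α-hydroxy aldehyde and adds to it (the third equivalent takes up the acetone released), and Cram-chelate control through the C10 alkoxide should direct attack from the methyl-bearing face to the (1R)-carbinol (C1–C2 bond).

Step 11
Reactants: 18
Product: 19 (2E,6R,7R,9S)-9,12-bis(tert-butyldimethylsilyloxy)-1-[(4-methoxybenzyl)oxy]-3,7-dimethyl-6-(triethylsilyloxy)dodec-2-en-10-yn-7-ol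
Conditions: TESOTf (1.1 equiv), 2,6-lutidine, CH2Cl2, −78 °C
Reagents that add atoms: triethylsilyl triflate, CC[Si](CC)(CC)OS(=O)(=O)C(F)(F)F
Why: At −78 °C the silyl triflate should take the secondary C1 hydroxyl and leave the tertiary C10 hydroxyl free; this ether masks the future C1 ketone through the annulation.

Step 12
Reactants: 19
Product: 20 (2E,6R,7R,9S)-9,12-bis(tert-butyldimethylsilyloxy)-1-[(4-methoxybenzyl)oxy]-3,7-dimethyl-6-(triethylsilyloxy)dodec-2-en-10-yn-7-yl acetate
Conditions: Ac2O, Et3N, DMAP (1 equiv), CH2Cl2, rt → 40 °C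
Reagents that add atoms: acetic anhydride, CC(=O)OC(C)=O
Why: DMAP-catalysed acylation of the only free hydroxyl installs the tertiary C10 acetate of the target.

Step 13
Reactants: 20
Product: 21 (2E,6R,7R,9S)-9,12-bis(tert-butyldimethylsilyloxy)-1-hydroxy-3,7-dimethyl-6-(triethylsilyloxy)dodec-2-en-10-yn-7-yl acetate
Conditions: DDQ, CH2Cl2/pH 7 phosphate buffer, 0 °C
Reagents that add atoms: none
Why: Buffered oxidative cleavage of the allylic PMB ether should free the C6 alcohol and leave the silyl ethers, the acetate and the alkyne in place.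

Step 14
Reactants: 21
Product: 22 (3R,4R,6S)-6,9-bis(tert-butyldimethylsilyloxy)-1-[(2R,3R)-3-(hydroxymethyl)-2-methyloxiran-2-yl]-4-methyl-3-(triethylsilyloxy)non-7-yn-4-yl acetate
Conditions: Ti(OiPr)4 (10 mol%), D-(−)-diethyl tartrate (12 mol%), t-BuOOH, 4 Å molecular sieves, CH2Cl2, −20 °C
Reagents that add atoms: tert-butyl hydroperoxide, CC(C)(C)OO
Why: Sharpless asymmetric epoxidation of the (E)-3-methyl allylic alcohol with the D-(−)-tartrate should give the (4R,5R)-epoxide under reagent control, the mirror image of the result of the L-(+)-ligand with geraniol-type alcohols.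

Step 15
Reactants: 22
Product: 23 (3R,4R,6S)-6,9-bis(tert-butyldimethylsilyloxy)-1-[(2R,3S)-3-formyl-2-methyloxiran-2-yl]-4-methyl-3-(triethylsilyloxy)non-7-yn-4-yl acetate (the ynal)
Conditions: Dess–Martin periodinane, NaHCO3, CH2Cl2, 0 °C → rt
Reagents that add atoms: none
Why: Dess–Martin oxidation under bicarbonate buffer should give the α,β-epoxy aldehyde without opening the epoxide or epimerising C5.

Step 16
Reactants: 23
Product: 26 (1R,4R,5R,6S,8S,10R)-10-acetoxy-8,13-bis(tert-butyldimethylsilyloxy)-4,5-epoxy-1-(triethylsilyloxy)germacr-7(11)-en-12,6-olide, via oxatitanacyclopentene 24 (not isolated), via acyltitanium complex 25 (not isolated)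
Conditions: Cp2Ti(PMe3)2 (1.2 equiv), toluene, slow addition of 23 (final 1 mM), rt; then CO (1–2 atm), rt → 60 °C; air, filtration
Reagents that add atoms: carbon monoxide, [C-]#[O+]
Why: Proposed new method: loss of PMe3 lets divalent titanium bind the C7≡C11 alkyne as a titanacyclopropene, the C6 aldehyde inserts into its Ti–C7 bond to give oxatitanacyclopentene 24 (C6–C7), CO inserts into the Ti–C11 bond to give acyl complex 25 (C11–C12), and C–O reductive elimination forms O6–C12 and releases Cp2Ti(CO)2. The closest known reaction type is the titanocene-mediated intramolecular hetero-Pauson–Khand reaction of short-tethered ynals and ynones to fused butenolides; a ten-membered tether has not been shown. The ten-membered carbocycle closes in the aldehyde insertion as a 10-exo-dig closure onto C7 with C11 left outside the ring, and the butenolide closes in the reductive elimination as a five-membered acyl–oxygen closure. C6 (S) should be set by the C4–C5 epoxide and the tether: C7 enters anti to the C5–O bond in the rotamer that puts the titanium-bound aldehyde oxygen next to H5 and not next to the fully substituted C4, which is the H5/H6-antiperiplanar arrangement of the product ring. The step needs bonding at C7 and not C11 (ten- against eleven-membered ring, secured only by the shorter tether path and by the strain of an in-ring E-alkene in the endo mode), reaction at the aldehyde only (secured by carrying C1 as its silyl ether) and survival of the epoxide and the propargylic C–O bonds (silyl ethers are poor leaving groups). High dilution should hold back intermolecular coupling.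

Step 17
Reactants: 26
Product: 27 (1R,4R,5R,6S,8S,10R)-10-acetoxy-8,13-bis(tert-butyldimethylsilyloxy)-4,5-epoxy-1-hydroxygermacr-7(11)-en-12,6-olide
Conditions: HF·pyridine, pyridine, THF, 0 °C; NaHCO3 work-up, used at once
Reagents that add atoms: none
Why: Buffered HF·pyridine should cleave the triethylsilyl ether well before the two TBS ethers, and the hydroxy epoxide is kept cold and acid-free so that neither 1,4-transannular epoxide opening nor acetyl migration from O10 to O1 sets in.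

Step 18
Reactants: 27
Product: 28 (4R,5R,6S,8S,10R)-10-acetoxy-8,13-bis(tert-butyldimethylsilyloxy)-4,5-epoxy-1-oxogermacr-7(11)-en-12,6-olide
Conditions: Dess–Martin periodinane, NaHCO3, CH2Cl2, 0 °C
Reagents that add atoms: none
Why: Dess–Martin oxidation of the only free (secondary) alcohol gives the C1 ketone under non-acidic conditions.

Step 19
Reactants: 28
Product: 29 (4R,5R,6S,8S,10R)-10-acetoxy-4,5-epoxy-8,13-dihydroxy-1-oxogermacr-7(11)-en-12,6-olide
Conditions: HF·pyridine (excess), pyridine, THF, 0 °C → rt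
Reagents that add atoms: none
Why: Longer exposure to buffered HF·pyridine should remove the primary and the secondary allylic TBS ethers while the esters, lactone and epoxide remain.

Step 20
Reactants: 29
Product: 30 (4R,5R,6S,8S,10R)-10,13-diacetoxy-4,5-epoxy-8-hydroxy-1-oxogermacr-7(11)-en-12,6-olide
Conditions: AcCl (1.05 equiv), 2,4,6-collidine, CH2Cl2, −78 °C
Reagents that add atoms: acetyl chloride, CC(Cl)=O
Why: Acetyl chloride with collidine at −78 °C should acetylate the primary C13 hydroxyl selectively over the secondary C8 hydroxyl.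

Step 21
Reactants: 30
Product: 31 (4R,5R,6S,8S,10R)-10,13-diacetoxy-4,5-epoxy-1-oxo-8-[(E)-2-methylbut-2-enoyloxy]germacr-7(11)-en-12,6-olide (target)
Conditions: (E)-2-methylbut-2-enoyl chloride, pyridine, DMAP (cat.), CH2Cl2, 0 °C → rt; buffered work-up
Reagents that add atoms: tigloyl chloride, C/C=C(\C)C(Cl)=O
Why: DMAP-catalysed acylation of the C8 alcohol with the (E)-acid chloride should give the tiglate without change at C8 or in the alkene geometry.

**Compound list**

1 | (R)-citramalic acid, (2R)-2-hydroxy-2-methylbutanedioic acid | OC(=O)C[C@@](C)(O)C(O)=O | starting material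
2 | 2-[(4R)-2,2,4-trimethyl-5-oxo-1,3-dioxolan-4-yl]acetic acid | OC(=O)C[C@@]1(C)OC(C)(C)OC1=O | intermediate
3 | tert-butyldimethyl(prop-2-yn-1-yloxy)silane | C#CCO[Si](C)(C)C(C)(C)C | starting material
4 | 2-[(4R)-2,2,4-trimethyl-5-oxo-1,3-dioxolan-4-yl]acetyl chloride | ClC(=O)C[C@@]1(C)OC(C)(C)OC1=O | intermediate (not isolated)
5 | (5R)-5-[5-(tert-butyldimethylsilyloxy)-2-oxopent-3-yn-1-yl]-2,2,5-trimethyl-1,3-dioxolan-4-one | CC(C)(C)[Si](C)(C)OCC#CC(=O)C[C@@]1(C)OC(C)(C)OC1=O | intermediate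
6 | (5R)-5-[(2S)-5-(tert-butyldimethylsilyloxy)-2-hydroxypent-3-yn-1-yl]-2,2,5-trimethyl-1,3-dioxolan-4-one | CC(C)(C)[Si](C)(C)OCC#C[C@@H](O)C[C@@]1(C)OC(C)(C)OC1=O | intermediate
7 | (5R)-5-[(2S)-2,5-bis(tert-butyldimethylsilyloxy)pent-3-yn-1-yl]-2,2,5-trimethyl-1,3-dioxolan-4-one | CC(C)(C)[Si](C)(C)OCC#C[C@@H](O[Si](C)(C)C(C)(C)C)C[C@@]1(C)OC(C)(C)OC1=O | intermediate
8 | (5R)-5-[(2S)-2,5-bis(tert-butyldimethylsilyloxy)pent-3-yn-1-yl]-2,2,5-trimethyl-1,3-dioxolan-4-ol, anomer mixture | CC(C)(C)[Si](C)(C)OCC#C[C@@H](O[Si](C)(C)C(C)(C)C)C[C@@]1(C)OC(C)(C)OC1O | intermediate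
9 | tert-butyl(but-3-yn-1-yloxy)dimethylsilane | C#CCCO[Si](C)(C)C(C)(C)C | starting material
10 | [(1E)-4-(tert-butyldimethylsilyloxy)-2-methylbut-1-en-1-yl]dimethylalane | C[Al](C)/C=C(\C)CCO[Si](C)(C)C(C)(C)C | intermediate (not isolated)
11 | lithium butyl[(1E)-4-(tert-butyldimethylsilyloxy)-2-methylbut-1-en-1-yl]dimethylaluminate | [Li+].CCCC[Al-](C)(C)/C=C(\C)CCO[Si](C)(C)C(C)(C)C | intermediate (not isolated)
12 | (2E)-5-(tert-butyldimethylsilyloxy)-3-methylpent-2-en-1-ol | OC/C=C(\C)CCO[Si](C)(C)C(C)(C)C | intermediate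
13 | tert-butyl({(3E)-5-[(4-methoxybenzyl)oxy]-3-methylpent-3-en-1-yl}oxy)dimethylsilane | COc1ccc(COC/C=C(\C)CCO[Si](C)(C)C(C)(C)C)cc1 | intermediate
14 | (3E)-5-[(4-methoxybenzyl)oxy]-3-methylpent-3-en-1-ol | COc1ccc(COC/C=C(\C)CCO)cc1 | intermediate
15 | 1-({[(2E)-5-bromo-3-methylpent-2-en-1-yl]oxy}methyl)-4-methoxybenzene | COc1ccc(COC/C=C(\C)CCBr)cc1 | intermediate
16 | {(3E)-5-[(4-methoxybenzyl)oxy]-3-methylpent-3-en-1-yl}magnesium bromide | COc1ccc(COC/C=C(\C)CC[Mg]Br)cc1 | intermediate (not isolated)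
17 | bromomagnesium alkoxide of (2R,4S)-4,7-bis(tert-butyldimethylsilyloxy)-2-hydroxy-2-methylhept-5-ynal | O=C[C@](C)(O[Mg]Br)C[C@H](O[Si](C)(C)C(C)(C)C)C#CCO[Si](C)(C)C(C)(C)C | intermediate (not isolated)
18 | (2E,6R,7R,9S)-9,12-bis(tert-butyldimethylsilyloxy)-1-[(4-methoxybenzyl)oxy]-3,7-dimethyldodec-2-en-10-yne-6,7-diol | COc1ccc(COC/C=C(\C)CC[C@@H](O)[C@](C)(O)C[C@H](O[Si](C)(C)C(C)(C)C)C#CCO[Si](C)(C)C(C)(C)C)cc1 | intermediate
19 | (2E,6R,7R,9S)-9,12-bis(tert-butyldimethylsilyloxy)-1-[(4-methoxybenzyl)oxy]-3,7-dimethyl-6-(triethylsilyloxy)dodec-2-en-10-yn-7-ol | COc1ccc(COC/C=C(\C)CC[C@@H](O[Si](CC)(CC)CC)[C@](C)(O)C[C@H](O[Si](C)(C)C(C)(C)C)C#CCO[Si](C)(C)C(C)(C)C)cc1 | intermediate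
20 | (2E,6R,7R,9S)-9,12-bis(tert-butyldimethylsilyloxy)-1-[(4-methoxybenzyl)oxy]-3,7-dimethyl-6-(triethylsilyloxy)dodec-2-en-10-yn-7-yl acetate | COc1ccc(COC/C=C(\C)CC[C@@H](O[Si](CC)(CC)CC)[C@](C)(OC(C)=O)C[C@H](O[Si](C)(C)C(C)(C)C)C#CCO[Si](C)(C)C(C)(C)C)cc1 | intermediate
21 | (2E,6R,7R,9S)-9,12-bis(tert-butyldimethylsilyloxy)-1-hydroxy-3,7-dimethyl-6-(triethylsilyloxy)dodec-2-en-10-yn-7-yl acetate | OC/C=C(\C)CC[C@@H](O[Si](CC)(CC)CC)[C@](C)(OC(C)=O)C[C@H](O[Si](C)(C)C(C)(C)C)C#CCO[Si](C)(C)C(C)(C)C | intermediate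
22 | (3R,4R,6S)-6,9-bis(tert-butyldimethylsilyloxy)-1-[(2R,3R)-3-(hydroxymethyl)-2-methyloxiran-2-yl]-4-methyl-3-(triethylsilyloxy)non-7-yn-4-yl acetate | OC[C@H]1O[C@]1(C)CC[C@@H](O[Si](CC)(CC)CC)[C@](C)(OC(C)=O)C[C@H](O[Si](C)(C)C(C)(C)C)C#CCO[Si](C)(C)C(C)(C)C | intermediate
23 | (3R,4R,6S)-6,9-bis(tert-butyldimethylsilyloxy)-1-[(2R,3S)-3-formyl-2-methyloxiran-2-yl]-4-methyl-3-(triethylsilyloxy)non-7-yn-4-yl acetate | O=C[C@H]1O[C@]1(C)CC[C@@H](O[Si](CC)(CC)CC)[C@](C)(OC(C)=O)C[C@H](O[Si](C)(C)C(C)(C)C)C#CCO[Si](C)(C)C(C)(C)C | intermediate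
24 | oxatitanacyclopentene: Cp2Ti bound to O6 and C11, ten-membered ring closed at C6–C7 | CC(C)(C)[Si](C)(C)O[C@H]1C[C@@](C)(OC(C)=O)[C@H](O[Si](CC)(CC)CC)CC[C@@]2(C)O[C@@H]2[C@H]2O[Ti+2]C(CO[Si](C)(C)C(C)(C)C)=C12.[CH-]1C=CC=C1.[CH-]1C=CC=C1 | intermediate (not isolated)
25 | acyltitanium complex: Cp2Ti bound to O6 and to the C12 acyl carbon | CC(C)(C)[Si](C)(C)O[C@H]1C[C@@](C)(OC(C)=O)[C@H](O[Si](CC)(CC)CC)CC[C@@]2(C)O[C@@H]2[C@H]2O[Ti+2]C(=O)C(CO[Si](C)(C)C(C)(C)C)=C12.[CH-]1C=CC=C1.[CH-]1C=CC=C1 | intermediate (not isolated)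
26 | (1R,4R,5R,6S,8S,10R)-10-acetoxy-8,13-bis(tert-butyldimethylsilyloxy)-4,5-epoxy-1-(triethylsilyloxy)germacr-7(11)-en-12,6-olide | CC(C)(C)[Si](C)(C)O[C@H]1C[C@@](C)(OC(C)=O)[C@H](O[Si](CC)(CC)CC)CC[C@@]2(C)O[C@@H]2[C@H]2OC(=O)C(CO[Si](C)(C)C(C)(C)C)=C12 | intermediate
27 | (1R,4R,5R,6S,8S,10R)-10-acetoxy-8,13-bis(tert-butyldimethylsilyloxy)-4,5-epoxy-1-hydroxygermacr-7(11)-en-12,6-olide | CC(C)(C)[Si](C)(C)O[C@H]1C[C@@](C)(OC(C)=O)[C@H](O)CC[C@@]2(C)O[C@@H]2[C@H]2OC(=O)C(CO[Si](C)(C)C(C)(C)C)=C12 | intermediate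
28 | (4R,5R,6S,8S,10R)-10-acetoxy-8,13-bis(tert-butyldimethylsilyloxy)-4,5-epoxy-1-oxogermacr-7(11)-en-12,6-olide | CC(C)(C)[Si](C)(C)O[C@H]1C[C@@](C)(OC(C)=O)C(=O)CC[C@@]2(C)O[C@@H]2[C@H]2OC(=O)C(CO[Si](C)(C)C(C)(C)C)=C12 | intermediate
29 | (4R,5R,6S,8S,10R)-10-acetoxy-4,5-epoxy-8,13-dihydroxy-1-oxogermacr-7(11)-en-12,6-olide | O[C@H]1C[C@@](C)(OC(C)=O)C(=O)CC[C@@]2(C)O[C@@H]2[C@H]2OC(=O)C(CO)=C12 | intermediate
30 | (4R,5R,6S,8S,10R)-10,13-diacetoxy-4,5-epoxy-8-hydroxy-1-oxogermacr-7(11)-en-12,6-olide | O[C@H]1C[C@@](C)(OC(C)=O)C(=O)CC[C@@]2(C)O[C@@H]2[C@H]2OC(=O)C(COC(C)=O)=C12 | intermediate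
31 | (4R,5R,6S,8S,10R)-10,13-diacetoxy-4,5-epoxy-1-oxo-8-tigloyloxygermacr-7(11)-en-12,6-olide, CNP0175424.1 | C/C=C(\C)C(=O)O[C@H]1C[C@@](C)(OC(C)=O)C(=O)CC[C@@]2(C)O[C@@H]2[C@H]2OC(=O)C(COC(C)=O)=C12 | target

**Step count**
Total steps: 21. Longest linear sequence: 17 steps (steps 1–5 and 10–21, from (R)-citramalic acid); steps 6–9 make the C2–C6 fragment.

**Steps most likely to fail**

1. Step 16 (the titanium annulation). Intermolecular coupling may outrun the ten-membered closure, C–C bonding may occur at C11, divalent titanium may open the epoxy aldehyde reductively, or the other aldehyde rotamer may react and give the 6-epimer. Changing the metal alone would be a change of conditions only. The fallback makes the C6–C7 bond and the lactone in separate known steps, a Nozaki–Hiyama–Kishi macrocyclisation of a 2-iodo-1-alkene followed by ring-closing metathesis; it sets out from acid chloride 4 and comes back at 26. Stille acylation of 4 with tributyl(vinyl)stannane (Pd(PPh3)4) would give the vinyl ketone F1, and α-iodination (I2, pyridine) the iodoenone F2. Reduction with (R)-Me-CBS oxazaborolidine and catecholborane should give the (S)-iodo allylic alcohol F3, and TBSOTf the silyl ether F4. The operations of steps 5 and 10–15 would then give in turn the lactol F5, the diol F6, the triethylsilyl ether F7, the acetate F8, the allylic alcohol F9, the epoxy alcohol F10 and the epoxy aldehyde F11. CrCl2 with NiCl2 (cat.) in DMSO/THF at high dilution should close the ten-membered ring to the macrocyclic allylic alcohol F12 (C6–OH, C7=CH2). Esterification with 2-[(tert-butyldimethylsilyloxy)methyl]acrylic acid (carbodiimide, DMAP; under Mitsunobu conditions with inversion if the 6-epimer is formed) would give the acrylate F13. Ring-closing metathesis with the second-generation Hoveyda–Grubbs catalyst (toluene, 80 °C) would then form the C7=C11 bond of the butenolide and give 26.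

2. Step 10 (Grignard addition to the lactol). The lactol may open sluggishly, the reagent may be lost to the released acetone or to cyclopropylcarbinyl rearrangement with β-elimination of the allylic ether, and facial control at C1 may be poor. The fallback makes the aldehyde as a discrete compound; it sets out from dioxolanone 7 and comes back at 18. LiBH4 (THF, 0 °C) would reduce 7 to the primary/tertiary diol F14, and TEMPO with PhI(OAc)2 would oxidise the primary alcohol only to the α-hydroxy aldehyde F15. F15 is added at −78 °C to 2.2 equivalents of 16, where the same magnesium chelate should give 18. The minor C1 epimer can be carried separately, since C1 becomes the ketone in step 18.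

3. Step 12 (acetylation of the tertiary C10 hydroxyl). Acylation beside the bulky C1 silyl ether may be very slow, and the triethylsilyl group may migrate from O1 to O10 under forcing basic conditions. The fallback delivers the acetyl group through a cyclic orthoester; it sets out from diol 18 and comes back at 20. MeC(OMe)3 with pyridinium tosylate would give the cyclic orthoester F16. Mild hydrolysis (AcOH/H2O/THF, 0 °C) should open it to the ester of the more hindered tertiary oxygen, the hydroxy acetate F17. This is silylated at once (TESOTf, 2,6-lutidine, −78 °C), before the acetyl group can migrate, to give 20.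

**Further compounds**

F1 | step 16 | (5R)-2,2,5-trimethyl-5-(2-oxobut-3-en-1-yl)-1,3-dioxolan-4-one | C=CC(=O)C[C@@]1(C)OC(C)(C)OC1=O
F2 | step 16 | (5R)-5-(3-iodo-2-oxobut-3-en-1-yl)-2,2,5-trimethyl-1,3-dioxolan-4-one | C=C(I)C(=O)C[C@@]1(C)OC(C)(C)OC1=O
F3 | step 16 | (5R)-5-[(2S)-2-hydroxy-3-iodobut-3-en-1-yl]-2,2,5-trimethyl-1,3-dioxolan-4-one | C=C(I)[C@@H](O)C[C@@]1(C)OC(C)(C)OC1=O
F4 | step 16 | (5R)-5-[(2S)-2-(tert-butyldimethylsilyloxy)-3-iodobut-3-en-1-yl]-2,2,5-trimethyl-1,3-dioxolan-4-one | C=C(I)[C@@H](O[Si](C)(C)C(C)(C)C)C[C@@]1(C)OC(C)(C)OC1=O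
F5 | step 16 | (5R)-5-[(2S)-2-(tert-butyldimethylsilyloxy)-3-iodobut-3-en-1-yl]-2,2,5-trimethyl-1,3-dioxolan-4-ol | C=C(I)[C@@H](O[Si](C)(C)C(C)(C)C)C[C@@]1(C)OC(C)(C)OC1O
F6 | step 16 | (2E,6R,7R,9S)-9-(tert-butyldimethylsilyloxy)-10-iodo-1-[(4-methoxybenzyl)oxy]-3,7-dimethylundeca-2,10-diene-6,7-diol | COc1ccc(COC/C=C(\C)CC[C@@H](O)[C@](C)(O)C[C@H](O[Si](C)(C)C(C)(C)C)C(I)=C)cc1
F7 | step 16 | (2E,6R,7R,9S)-9-(tert-butyldimethylsilyloxy)-10-iodo-1-[(4-methoxybenzyl)oxy]-3,7-dimethyl-6-(triethylsilyloxy)undeca-2,10-dien-7-ol | COc1ccc(COC/C=C(\C)CC[C@@H](O[Si](CC)(CC)CC)[C@](C)(O)C[C@H](O[Si](C)(C)C(C)(C)C)C(I)=C)cc1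
F8 | step 16 | (2E,6R,7R,9S)-9-(tert-butyldimethylsilyloxy)-10-iodo-1-[(4-methoxybenzyl)oxy]-3,7-dimethyl-6-(triethylsilyloxy)undeca-2,10-dien-7-yl acetate | COc1ccc(COC/C=C(\C)CC[C@@H](O[Si](CC)(CC)CC)[C@](C)(OC(C)=O)C[C@H](O[Si](C)(C)C(C)(C)C)C(I)=C)cc1
F9 | step 16 | (2E,6R,7R,9S)-9-(tert-butyldimethylsilyloxy)-1-hydroxy-10-iodo-3,7-dimethyl-6-(triethylsilyloxy)undeca-2,10-dien-7-yl acetate | OC/C=C(\C)CC[C@@H](O[Si](CC)(CC)CC)[C@](C)(OC(C)=O)C[C@H](O[Si](C)(C)C(C)(C)C)C(I)=C
F10 | step 16 | (3R,4R,6S)-6-(tert-butyldimethylsilyloxy)-1-[(2R,3R)-3-(hydroxymethyl)-2-methyloxiran-2-yl]-7-iodo-4-methyl-3-(triethylsilyloxy)oct-7-en-4-yl acetate | OC[C@H]1O[C@]1(C)CC[C@@H](O[Si](CC)(CC)CC)[C@](C)(OC(C)=O)C[C@H](O[Si](C)(C)C(C)(C)C)C(I)=C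
F11 | step 16 | (3R,4R,6S)-6-(tert-butyldimethylsilyloxy)-1-[(2R,3S)-3-formyl-2-methyloxiran-2-yl]-7-iodo-4-methyl-3-(triethylsilyloxy)oct-7-en-4-yl acetate | O=C[C@H]1O[C@]1(C)CC[C@@H](O[Si](CC)(CC)CC)[C@](C)(OC(C)=O)C[C@H](O[Si](C)(C)C(C)(C)C)C(I)=C
F12 | step 16 | ten-membered allylic alcohol: (1R,4R,5R,6S,8S,10R)-10-acetoxy-8-(tert-butyldimethylsilyloxy)-4,5-epoxy-6-hydroxy-4,10-dimethyl-7-methylidene-1-(triethylsilyloxy)cyclodecane | CC(C)(C)[Si](C)(C)O[C@H]1C[C@@](C)(OC(C)=O)[C@H](O[Si](CC)(CC)CC)CC[C@@]2(C)O[C@@H]2[C@@H](O)C1=C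
F13 | step 16 | 2-[(tert-butyldimethylsilyloxy)methyl]acrylate of F12 at O6 | CC(C)(C)[Si](C)(C)O[C@H]1C[C@@](C)(OC(C)=O)[C@H](O[Si](CC)(CC)CC)CC[C@@]2(C)O[C@@H]2[C@@H](OC(=O)C(=C)CO[Si](C)(C)C(C)(C)C)C1=C
F14 | step 10 | (2R,4S)-4,7-bis(tert-butyldimethylsilyloxy)-2-methylhept-5-yne-1,2-diol | OC[C@](C)(O)C[C@H](O[Si](C)(C)C(C)(C)C)C#CCO[Si](C)(C)C(C)(C)C
F15 | step 10 | (2R,4S)-4,7-bis(tert-butyldimethylsilyloxy)-2-hydroxy-2-methylhept-5-ynal | O=C[C@](C)(O)C[C@H](O[Si](C)(C)C(C)(C)C)C#CCO[Si](C)(C)C(C)(C)C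
F16 | step 12 | cyclic orthoacetate of 18: 2-methoxy-2-methyl-1,3-dioxolane spanning O1 and O10 | COc1ccc(COC/C=C(\C)CC[C@H]2OC(C)(OC)O[C@]2(C)C[C@H](O[Si](C)(C)C(C)(C)C)C#CCO[Si](C)(C)C(C)(C)C)cc1
F17 | step 12 | (2E,6R,7R,9S)-9,12-bis(tert-butyldimethylsilyloxy)-6-hydroxy-1-[(4-methoxybenzyl)oxy]-3,7-dimethyldodec-2-en-10-yn-7-yl acetate | COc1ccc(COC/C=C(\C)CC[C@@H](O)[C@](C)(OC(C)=O)C[C@H](O[Si](C)(C)C(C)(C)C)C#CCO[Si](C)(C)C(C)(C)C)cc1
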